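**Strategy.** The two bicyclic halves are mirror-image units joined by an ester, so one catalytic route is run in both antipodal series and the antipodes are then esterified. In each half the tertiary carbinol C9 lies β to the lactone carbonyl C1 (2-benzoxepine numbering): an aldol retron across the C9–C9a bond of the cyclohexane ring. The seven-membered lactone is therefore built first, as a monocyclic α-bromo lactone carrying a stereodefined keto side chain on the future C5a. SmI2 then converts it into a samarium enolate that closes the cyclohexane onto the ketone, setting C9 and C9a in one operation. The left-hand cyclisation is the last ring closure of the route.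

Key step: step 17

Remark: the right-hand unit of the target is the enantiomer of the left-hand unit (left 5aS,6R,9S,9aS; right 5aR,6S,9R,9aR; locants C1 lactone C=O, O2, C3, C4, C5, C5a, C6 isopropyl, C7, C8, C9 carbinol, C9a), so both antipodes of the monomer are made.

**Shared building block**

Step 1
Reactants: 1 but-3-ene-1,2-diol (racemic)
Product: 2 1-[(tert-butyldiphenylsilyl)oxy]but-3-en-2-ol (racemic)
Conditions: TBDPSCl (1.0 equiv.), imidazole, CH2Cl2, 0 °C
Reagents that add atoms: tert-butyl(chloro)diphenylsilane, CC(C)(C)[Si](Cl)(c1ccccc1)c1ccccc1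
Why: The bulky silyl chloride should silylate the primary hydroxyl selectively (selective monosilylation); the carbinol centre is destroyed in step 2, so the racemate serves.

Step 2
Reactants: 2 1-[(tert-butyldiphenylsilyl)oxy]but-3-en-2-ol
Product: 3 1-[(tert-butyldiphenylsilyl)oxy]but-3-en-2-one
Conditions: Dess–Martin periodinane, NaHCO3, CH2Cl2, 0 °C to rt; used at once
Reagents that add atoms: none
Why: Dess–Martin oxidation of the secondary allylic alcohol should give the vinyl ketone under buffered conditions that spare the silyl ether.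

**Right-hand (alcohol) half, antipodal series**

Step 3
Reactants: 3 1-[(tert-butyldiphenylsilyl)oxy]but-3-en-2-one; 4 3-methylbutanal
Product: 5 (2S)-6-[(tert-butyldiphenylsilyl)oxy]-5-oxo-2-(propan-2-yl)hexanal
Conditions: (S)-2-[methoxy(diphenyl)methyl]pyrrolidine (5 mol%), ethyl 3,4-dihydroxybenzoate (20 mol%), 4 (2 equiv.), neat, 4 °C
Reagents that add atoms: none
Why: Enamine-catalysed Michael addition of the aldehyde to the vinyl ketone; the diarylmethyl arm of the (S)-catalyst shields one face of the E-enamine, so C2 should form as S.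

Step 4
Reactants: 5 (2S)-keto aldehyde; 6 (triphenylphosphoranylidene)acetaldehyde
Product: 7 (2E,4S)-8-[(tert-butyldiphenylsilyl)oxy]-7-oxo-4-(propan-2-yl)oct-2-enal
Conditions: toluene, 70 °C
Reagents that add atoms: none
Why: Wittig olefination with the stabilised formyl ylide should be selective for the aldehyde over the ketone and give the E-enal without touching C4.

Step 5
Reactants: 7 (2E,4S)-enal; 8 potassium trifluoro[(E)-2-phenylethenyl]borate
Product: 9 (3S,4S)-8-[(tert-butyldiphenylsilyl)oxy]-7-oxo-3-[(E)-2-phenylethenyl]-4-(propan-2-yl)octanal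
Conditions: (2R,5R)-5-benzyl-2-tert-butyl-3-methylimidazolidin-4-one·HCl (20 mol%), HF (1 equiv.), DME, −20 °C
Reagents that add atoms: none
Why: Iminium-catalysed conjugate transfer of the styryl group from the trifluoroborate (organocatalytic Friedel–Crafts-type vinylation); the (2R,5R)-catalyst blocks one face of the E-iminium ion and should override the weak bias of C4 to set C3 as S, styryl syn to isopropyl along C2–C5.

Step 6
Reactants: 9 (3S,4S)-aldehyde
Product: 11 (3S,4S)-2-bromo-8-[(tert-butyldiphenylsilyl)oxy]-7-oxo-3-[(E)-2-phenylethenyl]-4-(propan-2-yl)octanoic acid (both C2 epimers), via bromo aldehyde 10 (not isolated)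
Conditions: 4,4-dibromo-2,6-di-tert-butylcyclohexa-2,5-dien-1-one (1.05 equiv.), (2R,5R)-2,5-diphenylpyrrolidine (20 mol%), PhCO2H (20 mol%), CH2Cl2/pentane, −24 °C; then NaClO2, NaH2PO4, 2-methylbut-2-ene, t-BuOH/H2O, 0 °C
Reagents that add atoms: 4,4-dibromo-2,6-di-tert-butylcyclohexa-2,5-dien-1-one, CC(C)(C)C1=CC(Br)(Br)C=C(C(C)(C)C)C1=O; sodium chlorite, [Na+].[O-]Cl=O
Why: Enamine-catalysed α-bromination of the aldehyde followed by Pinnick oxidation in the same flask; only at the aldehyde stage can C2 be activated selectively beside the ketone, and its configuration is irrelevant because it later becomes an enolate carbon.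

Step 7
Reactants: 11 (3S,4S)-bromo acid; 12 tert-butyl 2-(hydroxymethyl)prop-2-enoate
Product: 13 2-(tert-butoxycarbonyl)prop-2-en-1-yl (3S,4S)-2-bromo-8-[(tert-butyldiphenylsilyl)oxy]-7-oxo-3-[(E)-2-phenylethenyl]-4-(propan-2-yl)octanoate (both C2 epimers)
Conditions: DCC, DMAP (5 mol%), CH2Cl2, 0 °C
Reagents that add atoms: none
Why: Steglich esterification of the acid with the primary allylic alcohol under mild carbodiimide activation should leave the bromide, ketone and acrylate untouched.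

Step 8
Reactants: 13 bromo ester
Product: 14 tert-butyl (5R)-6-bromo-5-[(3S)-7-[(tert-butyldiphenylsilyl)oxy]-2-methyl-6-oxoheptan-3-yl]-7-oxo-2,5,6,7-tetrahydrooxepine-3-carboxylate (both C6 epimers)
Conditions: second-generation Hoveyda–Grubbs catalyst RuCl2(H2IMes)(=CH-C6H4-2-OiPr) (5 mol%), toluene (2 mM), 80 °C
Reagents that add atoms: none
Why: Ring-closing metathesis between the styryl alkene and the 1,1-disubstituted acrylate alkene should close the seven-membered lactone with loss of styrene, the ring fixing the geometry of the new trisubstituted alkene.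

Step 9
Reactants: 14 bromo lactone
Product: 16 tert-butyl (5aR,6S,9R,9aR)-9-{[(tert-butyldiphenylsilyl)oxy]methyl}-9-hydroxy-1-oxo-6-(propan-2-yl)-1,3,5a,6,7,8,9,9a-octahydro-2-benzoxepine-4-carboxylate, via samarium enolate 15 (not isolated)
Conditions: SmI2 (2.5 equiv.), THF, −78 °C; aq. NH4Cl
Reagents that add atoms: none
Why: Intramolecular samarium Reformatsky aldol (6-exo-trig), the mirror image of step 17 where the reasoning is given; the chelated chair transition state should set C9 and C9a as R,R.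

Step 10
Reactants: 16 silyl ether
Product: 17 tert-butyl (5aR,6S,9R,9aR)-9-hydroxy-9-(hydroxymethyl)-1-oxo-6-(propan-2-yl)-1,3,5a,6,7,8,9,9a-octahydro-2-benzoxepine-4-carboxylate
Conditions: HF·pyridine, pyridine, THF, 0 °C to rt
Reagents that add atoms: none
Why: Buffered fluoride desilylation should free the primary hydroxyl while the tert-butyl ester, lactone and tertiary alcohol survive.

**Left-hand (acid) half**

Step 11
Reactants: 3 1-[(tert-butyldiphenylsilyl)oxy]but-3-en-2-one; 4 3-methylbutanal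
Product: 18 (2R)-6-[(tert-butyldiphenylsilyl)oxy]-5-oxo-2-(propan-2-yl)hexanal
Conditions: (R)-2-[methoxy(diphenyl)methyl]pyrrolidine (5 mol%), ethyl 3,4-dihydroxybenzoate (20 mol%), 4 (2 equiv.), neat, 4 °C
Reagents that add atoms: none
Why: Enamine-catalysed Michael addition as in step 3 with the antipodal catalyst, which should set C2 as R.

Step 12
Reactants: 18 (2R)-keto aldehyde; 6 (triphenylphosphoranylidene)acetaldehyde
Product: 19 (2E,4R)-8-[(tert-butyldiphenylsilyl)oxy]-7-oxo-4-(propan-2-yl)oct-2-enal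
Conditions: toluene, 70 °C
Reagents that add atoms: none
Why: Aldehyde-selective Wittig olefination with the stabilised ylide should give the E-enal.

Step 13
Reactants: 19 (2E,4R)-enal; 8 potassium trifluoro[(E)-2-phenylethenyl]borate
Product: 20 (3R,4R)-8-[(tert-butyldiphenylsilyl)oxy]-7-oxo-3-[(E)-2-phenylethenyl]-4-(propan-2-yl)octanal
Conditions: (2S,5S)-5-benzyl-2-tert-butyl-3-methylimidazolidin-4-one·HCl (20 mol%), HF (1 equiv.), DME, −20 °C
Reagents that add atoms: none
Why: Iminium-catalysed styryl transfer as in step 5; the (2S,5S)-catalyst should leave the Re face of the β-carbon open and set C3 as R, syn to the isopropyl group.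

Step 14
Reactants: 20 (3R,4R)-aldehyde
Product: 22 (3R,4R)-2-bromo-8-[(tert-butyldiphenylsilyl)oxy]-7-oxo-3-[(E)-2-phenylethenyl]-4-(propan-2-yl)octanoic acid (both C2 epimers), via bromo aldehyde 21 (not isolated)
Conditions: 4,4-dibromo-2,6-di-tert-butylcyclohexa-2,5-dien-1-one (1.05 equiv.), (2R,5R)-2,5-diphenylpyrrolidine (20 mol%), PhCO2H (20 mol%), CH2Cl2/pentane, −24 °C; then NaClO2, NaH2PO4, 2-methylbut-2-ene, t-BuOH/H2O, 0 °C
Reagents that add atoms: 4,4-dibromo-2,6-di-tert-butylcyclohexa-2,5-dien-1-one, CC(C)(C)C1=CC(Br)(Br)C=C(C(C)(C)C)C1=O; sodium chlorite, [Na+].[O-]Cl=O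
Why: Enamine-catalysed α-bromination and Pinnick oxidation as in step 6; the C2 configuration does not matter.

Step 15
Reactants: 22 (3R,4R)-bromo acid; 12 tert-butyl 2-(hydroxymethyl)prop-2-enoate
Product: 23 2-(tert-butoxycarbonyl)prop-2-en-1-yl (3R,4R)-2-bromo-8-[(tert-butyldiphenylsilyl)oxy]-7-oxo-3-[(E)-2-phenylethenyl]-4-(propan-2-yl)octanoate (both C2 epimers)
Conditions: DCC, DMAP (5 mol%), CH2Cl2, 0 °C
Reagents that add atoms: none
Why: Steglich esterification as in step 7.

Step 16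
Reactants: 23 bromo ester
Product: 24 tert-butyl (5S)-6-bromo-5-[(3R)-7-[(tert-butyldiphenylsilyl)oxy]-2-methyl-6-oxoheptan-3-yl]-7-oxo-2,5,6,7-tetrahydrooxepine-3-carboxylate (both C6 epimers)
Conditions: second-generation Hoveyda–Grubbs catalyst RuCl2(H2IMes)(=CH-C6H4-2-OiPr) (5 mol%), toluene (2 mM), 80 °C
Reagents that add atoms: none
Why: Ring-closing metathesis as in step 8 should close the seven-membered lactone with loss of styrene.

Step 17
Reactants: 24 bromo lactone
Product: 26 tert-butyl (5aS,6R,9S,9aS)-9-{[(tert-butyldiphenylsilyl)oxy]methyl}-9-hydroxy-1-oxo-6-(propan-2-yl)-1,3,5a,6,7,8,9,9a-octahydro-2-benzoxepine-4-carboxylate, via samarium enolate 25 (not isolated)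
Conditions: SmI2 (2.5 equiv.), THF, −78 °C (slow addition of 24); aq. NH4Cl
Reagents that add atoms: none
Why: Samarium diiodide transfers two electrons to the C–Br bond α to the lactone carbonyl and gives the trivalent samarium enolate 25, which adds to the ketone carbon; the closest known reaction type is the intramolecular samarium Reformatsky aldol of α-bromo esters onto ketones. The cyclohexane closes by a 6-(enolexo)-exo-trig attack of C9a on C9, across the C5a–C9a bond of the lactone that already exists. C9 is controlled by a Zimmerman–Traxler chair in which samarium bridges the enolate and ketone oxygens; fused trans-decalin-like to the forming chair, it should put the C9–O bond equatorial and the CH2OSi group axial (9S, O trans to the lactone carbonyl). C9a is controlled by the same array: with the isopropyl group at C6 and the C5 ring bond at C5a both equatorial, the ring bonds at C5a and C9a should end trans (9aS). The step needs chemoselectivity for C–Br over ketone and enoate reduction, which the easy reduction of the α-bromo lactone and the absence of HMPA or a proton source at −78 °C should secure. It also needs diastereoselectivity, which the resident centres C5a and C6 should secure by fixing the chair.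

Step 18
Reactants: 26 tert-butyl ester
Product: 27 (5aS,6R,9S,9aS)-9-{[(tert-butyldiphenylsilyl)oxy]methyl}-9-hydroxy-1-oxo-6-(propan-2-yl)-1,3,5a,6,7,8,9,9a-octahydro-2-benzoxepine-4-carboxylic acid
Conditions: TFA/CH2Cl2 1:4, 0 °C to rt
Reagents that add atoms: none
Why: Acidolysis of the tert-butyl ester with loss of isobutene should leave the acid-stable silyl ether, the lactone and the deactivated tertiary alcohol intact.

**Union and deprotection**

Step 19
Reactants: 27 left-hand acid; 17 right-hand diol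
Product: 28 {(5aR,6S,9R,9aR)-4-(tert-butoxycarbonyl)-9-hydroxy-1-oxo-6-(propan-2-yl)-1,3,5a,6,7,8,9,9a-octahydro-2-benzoxepin-9-yl}methyl (5aS,6R,9S,9aS)-9-{[(tert-butyldiphenylsilyl)oxy]methyl}-9-hydroxy-1-oxo-6-(propan-2-yl)-1,3,5a,6,7,8,9,9a-octahydro-2-benzoxepine-4-carboxylate
Conditions: 2,4,6-trichlorobenzoyl chloride, Et3N, THF, 0 °C; then 17, DMAP, toluene, rt
Reagents that add atoms: none
Why: Yamaguchi esterification; only the primary hydroxyl of 17 should be acylated, the tertiary hydroxyls of both partners being too hindered, and no stereocentre is touched.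

Step 20
Reactants: 28 protected dimer
Product: 29 (5aR,6S,9R,9aR)-9-hydroxy-9-({[(5aS,6R,9S,9aS)-9-{[(tert-butyldiphenylsilyl)oxy]methyl}-9-hydroxy-1-oxo-6-(propan-2-yl)-1,3,5a,6,7,8,9,9a-octahydro-2-benzoxepine-4-carbonyl]oxy}methyl)-1-oxo-6-(propan-2-yl)-1,3,5a,6,7,8,9,9a-octahydro-2-benzoxepine-4-carboxylic acid
Conditions: TFA/CH2Cl2 1:4, 0 °C
Reagents that add atoms: none
Why: Acidolysis of the right-hand tert-butyl ester is done while the left-hand primary hydroxyl is still silylated, so that no free hydroxyl can attack the neighbouring lactone under acid.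

Step 21
Reactants: 29 silyl ether acid
Product: 30 CNP0340505.1, (5aR,6S,9R,9aR)-9-hydroxy-9-({[(5aS,6R,9S,9aS)-9-hydroxy-9-(hydroxymethyl)-1-oxo-6-(propan-2-yl)-1,3,5a,6,7,8,9,9a-octahydro-2-benzoxepine-4-carbonyl]oxy}methyl)-1-oxo-6-(propan-2-yl)-1,3,5a,6,7,8,9,9a-octahydro-2-benzoxepine-4-carboxylic acid
Conditions: HF·pyridine, pyridine, THF, 0 °C to rt
Reagents that add atoms: none
Why: Buffered fluoride desilylation comes last so that the primary hydroxyl cis to the lactone carbonyl is exposed only once and under non-basic conditions, which should limit translactonisation.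

**Compound list**

1 | but-3-ene-1,2-diol (racemic) | C=CC(O)CO | starting material
2 | 1-[(tert-butyldiphenylsilyl)oxy]but-3-en-2-ol (racemic) | C=CC(O)CO[Si](c1ccccc1)(c1ccccc1)C(C)(C)C | intermediate
3 | 1-[(tert-butyldiphenylsilyl)oxy]but-3-en-2-one | C=CC(=O)CO[Si](c1ccccc1)(c1ccccc1)C(C)(C)C | intermediate
4 | 3-methylbutanal | CC(C)CC=O | starting material
5 | (2S)-6-[(tert-butyldiphenylsilyl)oxy]-5-oxo-2-(propan-2-yl)hexanal | CC(C)[C@@H](C=O)CCC(=O)CO[Si](c1ccccc1)(c1ccccc1)C(C)(C)C | intermediate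
6 | (triphenylphosphoranylidene)acetaldehyde | O=CC=P(c1ccccc1)(c1ccccc1)c1ccccc1 | starting material
7 | (2E,4S)-8-[(tert-butyldiphenylsilyl)oxy]-7-oxo-4-(propan-2-yl)oct-2-enal | CC(C)[C@@H](/C=C/C=O)CCC(=O)CO[Si](c1ccccc1)(c1ccccc1)C(C)(C)C | intermediate
8 | potassium trifluoro[(E)-2-phenylethenyl]borate | [K+].F[B-](F)(F)/C=C/c1ccccc1 | starting material
9 | (3S,4S)-8-[(tert-butyldiphenylsilyl)oxy]-7-oxo-3-[(E)-2-phenylethenyl]-4-(propan-2-yl)octanal | CC(C)[C@@H]([C@@H](CC=O)/C=C/c1ccccc1)CCC(=O)CO[Si](c1ccccc1)(c1ccccc1)C(C)(C)C | intermediate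
10 | (3S,4S)-2-bromo-8-[(tert-butyldiphenylsilyl)oxy]-7-oxo-3-[(E)-2-phenylethenyl]-4-(propan-2-yl)octanal (both C2 epimers) | CC(C)[C@@H]([C@@H](C(Br)C=O)/C=C/c1ccccc1)CCC(=O)CO[Si](c1ccccc1)(c1ccccc1)C(C)(C)C | intermediate
11 | (3S,4S)-2-bromo-8-[(tert-butyldiphenylsilyl)oxy]-7-oxo-3-[(E)-2-phenylethenyl]-4-(propan-2-yl)octanoic acid (both C2 epimers) | CC(C)[C@@H]([C@@H](C(Br)C(=O)O)/C=C/c1ccccc1)CCC(=O)CO[Si](c1ccccc1)(c1ccccc1)C(C)(C)C | intermediate
12 | tert-butyl 2-(hydroxymethyl)prop-2-enoate | C=C(CO)C(=O)OC(C)(C)C | starting material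
13 | 2-(tert-butoxycarbonyl)prop-2-en-1-yl (3S,4S)-2-bromo-8-[(tert-butyldiphenylsilyl)oxy]-7-oxo-3-[(E)-2-phenylethenyl]-4-(propan-2-yl)octanoate (both C2 epimers) | CC(C)[C@@H]([C@@H](C(Br)C(=O)OCC(=C)C(=O)OC(C)(C)C)/C=C/c1ccccc1)CCC(=O)CO[Si](c1ccccc1)(c1ccccc1)C(C)(C)C | intermediate
14 | tert-butyl (5R)-6-bromo-5-[(3S)-7-[(tert-butyldiphenylsilyl)oxy]-2-methyl-6-oxoheptan-3-yl]-7-oxo-2,5,6,7-tetrahydrooxepine-3-carboxylate (both C6 epimers) | CC(C)[C@@H]([C@@H]1C=C(C(=O)OC(C)(C)C)COC(=O)C1Br)CCC(=O)CO[Si](c1ccccc1)(c1ccccc1)C(C)(C)C | intermediate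
15 | diiodosamarium enolate of 14 after loss of bromide, tert-butyl (5R)-5-[(3S)-7-[(tert-butyldiphenylsilyl)oxy]-2-methyl-6-oxoheptan-3-yl]-7-[(diiodosamario)oxy]-2,5-dihydrooxepine-3-carboxylate | CC(C)[C@@H]([C@@H]1C=C(C(=O)OC(C)(C)C)COC(O[Sm](I)I)=C1)CCC(=O)CO[Si](c1ccccc1)(c1ccccc1)C(C)(C)C | intermediate
16 | tert-butyl (5aR,6S,9R,9aR)-9-{[(tert-butyldiphenylsilyl)oxy]methyl}-9-hydroxy-1-oxo-6-(propan-2-yl)-1,3,5a,6,7,8,9,9a-octahydro-2-benzoxepine-4-carboxylate | CC(C)[C@@H]1CC[C@](O)(CO[Si](c3ccccc3)(c3ccccc3)C(C)(C)C)[C@@H]2C(=O)OCC(C(=O)OC(C)(C)C)=C[C@@H]12 | intermediate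
17 | tert-butyl (5aR,6S,9R,9aR)-9-hydroxy-9-(hydroxymethyl)-1-oxo-6-(propan-2-yl)-1,3,5a,6,7,8,9,9a-octahydro-2-benzoxepine-4-carboxylate | CC(C)[C@@H]1CC[C@](O)(CO)[C@@H]2C(=O)OCC(C(=O)OC(C)(C)C)=C[C@@H]12 | intermediate
18 | (2R)-6-[(tert-butyldiphenylsilyl)oxy]-5-oxo-2-(propan-2-yl)hexanal | CC(C)[C@H](C=O)CCC(=O)CO[Si](c1ccccc1)(c1ccccc1)C(C)(C)C | intermediate
19 | (2E,4R)-8-[(tert-butyldiphenylsilyl)oxy]-7-oxo-4-(propan-2-yl)oct-2-enal | CC(C)[C@H](/C=C/C=O)CCC(=O)CO[Si](c1ccccc1)(c1ccccc1)C(C)(C)C | intermediate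
20 | (3R,4R)-8-[(tert-butyldiphenylsilyl)oxy]-7-oxo-3-[(E)-2-phenylethenyl]-4-(propan-2-yl)octanal | CC(C)[C@H]([C@H](CC=O)/C=C/c1ccccc1)CCC(=O)CO[Si](c1ccccc1)(c1ccccc1)C(C)(C)C | intermediate
21 | (3R,4R)-2-bromo-8-[(tert-butyldiphenylsilyl)oxy]-7-oxo-3-[(E)-2-phenylethenyl]-4-(propan-2-yl)octanal (both C2 epimers) | CC(C)[C@H]([C@H](C(Br)C=O)/C=C/c1ccccc1)CCC(=O)CO[Si](c1ccccc1)(c1ccccc1)C(C)(C)C | intermediate
22 | (3R,4R)-2-bromo-8-[(tert-butyldiphenylsilyl)oxy]-7-oxo-3-[(E)-2-phenylethenyl]-4-(propan-2-yl)octanoic acid (both C2 epimers) | CC(C)[C@H]([C@H](C(Br)C(=O)O)/C=C/c1ccccc1)CCC(=O)CO[Si](c1ccccc1)(c1ccccc1)C(C)(C)C | intermediate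
23 | 2-(tert-butoxycarbonyl)prop-2-en-1-yl (3R,4R)-2-bromo-8-[(tert-butyldiphenylsilyl)oxy]-7-oxo-3-[(E)-2-phenylethenyl]-4-(propan-2-yl)octanoate (both C2 epimers) | CC(C)[C@H]([C@H](C(Br)C(=O)OCC(=C)C(=O)OC(C)(C)C)/C=C/c1ccccc1)CCC(=O)CO[Si](c1ccccc1)(c1ccccc1)C(C)(C)C | intermediate
24 | tert-butyl (5S)-6-bromo-5-[(3R)-7-[(tert-butyldiphenylsilyl)oxy]-2-methyl-6-oxoheptan-3-yl]-7-oxo-2,5,6,7-tetrahydrooxepine-3-carboxylate (both C6 epimers) | CC(C)[C@H]([C@H]1C=C(C(=O)OC(C)(C)C)COC(=O)C1Br)CCC(=O)CO[Si](c1ccccc1)(c1ccccc1)C(C)(C)C | intermediate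
25 | diiodosamarium enolate of 24 after loss of bromide, tert-butyl (5S)-5-[(3R)-7-[(tert-butyldiphenylsilyl)oxy]-2-methyl-6-oxoheptan-3-yl]-7-[(diiodosamario)oxy]-2,5-dihydrooxepine-3-carboxylate | CC(C)[C@H]([C@H]1C=C(C(=O)OC(C)(C)C)COC(O[Sm](I)I)=C1)CCC(=O)CO[Si](c1ccccc1)(c1ccccc1)C(C)(C)C | intermediate
26 | tert-butyl (5aS,6R,9S,9aS)-9-{[(tert-butyldiphenylsilyl)oxy]methyl}-9-hydroxy-1-oxo-6-(propan-2-yl)-1,3,5a,6,7,8,9,9a-octahydro-2-benzoxepine-4-carboxylate | CC(C)[C@H]1CC[C@@](O)(CO[Si](c3ccccc3)(c3ccccc3)C(C)(C)C)[C@H]2C(=O)OCC(C(=O)OC(C)(C)C)=C[C@H]12 | intermediate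
27 | (5aS,6R,9S,9aS)-9-{[(tert-butyldiphenylsilyl)oxy]methyl}-9-hydroxy-1-oxo-6-(propan-2-yl)-1,3,5a,6,7,8,9,9a-octahydro-2-benzoxepine-4-carboxylic acid | CC(C)[C@H]1CC[C@@](O)(CO[Si](c3ccccc3)(c3ccccc3)C(C)(C)C)[C@H]2C(=O)OCC(C(=O)O)=C[C@H]12 | intermediate
28 | ester of acid 27 with the primary hydroxyl of 17 (left silyl ether, right tert-butyl ester; full name in step 19) | CC(C)[C@H]1CC[C@@](O)(CO[Si](c5ccccc5)(c5ccccc5)C(C)(C)C)[C@H]2C(=O)OCC(C(=O)OC[C@@]3(O)CC[C@@H](C(C)C)[C@@H]4C=C(C(=O)OC(C)(C)C)COC(=O)[C@H]43)=C[C@H]12 | intermediate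
29 | right-hand carboxylic acid of 28 with the left silyl ether retained (full name in step 20) | CC(C)[C@H]1CC[C@@](O)(CO[Si](c5ccccc5)(c5ccccc5)C(C)(C)C)[C@H]2C(=O)OCC(C(=O)OC[C@@]3(O)CC[C@@H](C(C)C)[C@@H]4C=C(C(=O)O)COC(=O)[C@H]43)=C[C@H]12 | intermediate
30 | CNP0340505.1 (full name in step 21) | CC(C)[C@H]1CC[C@@](O)(CO)[C@H]2C(=O)OCC(C(=O)OC[C@@]3(O)CC[C@@H](C(C)C)[C@@H]4C=C(C(=O)O)COC(=O)[C@H]43)=C[C@H]12 | target

**Step count.** 21 steps in total. The longest linear sequence is 13 steps (1, 2, 11–18, 19, 20, 21; the right-hand branch 1–10 is equally long up to step 19).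

**Steps most likely to fail**

Step 17 (and its mirror-image twin, step 9). The samarium aldol may close with poor facial selectivity at the enolate carbon, so that the ring bonds at C5a and C9a end cis while C9 is formed correctly. The fallback moves the ring fusion from kinetic to thermodynamic control. It sets out from 24; the cyclisation product, tert-butyl (5aS,6R,9S,9aR)-9-{[(tert-butyldiphenylsilyl)oxy]methyl}-9-hydroxy-1-oxo-6-(propan-2-yl)-1,3,5a,6,7,8,9,9a-octahydro-2-benzoxepine-4-carboxylate F1, is isolated and equilibrated with DBU in toluene. C9a is the only centre α to the lactone carbonyl, and the trans-fused isomer with both ring bonds equatorial should be favoured, so the route is rejoined at 26. In the antipodal series the same sequence runs from 14 through the (5aR,6S,9R,9aS) mirror image F2 to 16.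

Step 13 (and its twin, step 5). The iminium-catalysed styryl transfer may stall at the hindered β-carbon of the γ-branched enal, or the catalyst may fail to override the resident C4 centre. The fallback replaces organocatalysis by a Hayashi–Miyaura addition: 19 is treated with (E)-2-phenylethenylboronic acid, [RhCl(C2H4)2]2 (3 mol%), a chiral 2,5-diphenylbicyclo[2.2.2]octa-2,5-diene ligand and KOH in dioxane/water, and returns directly to 20. The antipodal ligand is used for 7 to 9. This fallback makes no new compound (F0).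

Step 16 (and its twin, step 8). Ring closure may be slow because the ester prefers the s-trans conformer and the 1,1-disubstituted acrylate alkene is unreactive, so oligomerisation could compete. The fallback forms the alkene first and the ring second. It sets out from 22: cross-metathesis with 12 (second-generation Hoveyda–Grubbs catalyst, CH2Cl2, 40 °C) should give (3S,4R)-2-bromo-3-[(1E)-2-(tert-butoxycarbonyl)-3-hydroxyprop-1-en-1-yl]-8-[(tert-butyldiphenylsilyl)oxy]-7-oxo-4-(propan-2-yl)octanoic acid F3. Shiina lactonisation (2-methyl-6-nitrobenzoic anhydride, DMAP, CH2Cl2, high dilution) then rejoins the route at 24. In the antipodal series the sequence runs from 11 through the (3R,4S) mirror image F4 to 14.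

**Further compounds**

F1 | step 17 | tert-butyl (5aS,6R,9S,9aR)-9-{[(tert-butyldiphenylsilyl)oxy]methyl}-9-hydroxy-1-oxo-6-(propan-2-yl)-1,3,5a,6,7,8,9,9a-octahydro-2-benzoxepine-4-carboxylate | CC(C)[C@H]1CC[C@@](O)(CO[Si](c3ccccc3)(c3ccccc3)C(C)(C)C)[C@@H]2C(=O)OCC(C(=O)OC(C)(C)C)=C[C@H]12
F2 | step 9 | tert-butyl (5aR,6S,9R,9aS)-9-{[(tert-butyldiphenylsilyl)oxy]methyl}-9-hydroxy-1-oxo-6-(propan-2-yl)-1,3,5a,6,7,8,9,9a-octahydro-2-benzoxepine-4-carboxylate | CC(C)[C@@H]1CC[C@](O)(CO[Si](c3ccccc3)(c3ccccc3)C(C)(C)C)[C@H]2C(=O)OCC(C(=O)OC(C)(C)C)=C[C@@H]12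
F0 | step 13 | none | none
F3 | step 16 | (3S,4R)-2-bromo-3-[(1E)-2-(tert-butoxycarbonyl)-3-hydroxyprop-1-en-1-yl]-8-[(tert-butyldiphenylsilyl)oxy]-7-oxo-4-(propan-2-yl)octanoic acid (both C2 epimers) | CC(C)[C@H]([C@H](C(Br)C(=O)O)/C=C(\CO)C(=O)OC(C)(C)C)CCC(=O)CO[Si](c1ccccc1)(c1ccccc1)C(C)(C)C
F4 | step 8 | (3R,4S)-2-bromo-3-[(1E)-2-(tert-butoxycarbonyl)-3-hydroxyprop-1-en-1-yl]-8-[(tert-butyldiphenylsilyl)oxy]-7-oxo-4-(propan-2-yl)octanoic acid (both C2 epimers) | CC(C)[C@@H]([C@@H](C(Br)C(=O)O)/C=C(\CO)C(=O)OC(C)(C)C)CCC(=O)CO[Si](c1ccccc1)(c1ccccc1)C(C)(C)C
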